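A factor of 3.90 separates amber from blue: both stand at 40 °C with 6.7 mM of free catalyst and the same feed, but amber is charged with 3.0 M of substrate and blue with 0.77 M.

| flask | substrate | free catalyst | temperature | remark | time |
|---|---|---|---|---|---|
| south-west | 0.77 M (fed, over 25 min) | 10 mM | 80 °C | run made earlier; the fed solution adds 0.25 times the starting volume |  |
| blue | 0.77 M (fed, over 25 min) | 6.7 mM | 40 °C | the fed solution adds 0.25 times the starting volume | 80 min |
| green | 3.0 M (fed, over 25 min) | 6.7 mM | 80 °C | the fed solution adds 0.25 times the starting volume | 80 min |
| ochre | 0.77 M (fed, over 25 min) | 6.7 mM | 80 °C | the fed solution adds 0.25 times the starting volume | 80 min |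
| amber | 3.0 M (fed, over 25 min) | 6.7 mM | 40 °C | the fed solution adds 0.25 times the starting volume | 80 min |

south-west run (percent of the substrate charged)

| time / min | target / % |
|---|---|
| 4.00 | 2 |
| 12.0 | 19 |
| 20.0 | 29 |
| 30.0 | 40 |
| 50.0 | 24 |

(scatter of a reading: 1.5 percentage points)

- for target the crystals are counted in
- charges are per starting volume, the dose included; the dosed solution carries all of it
- as a solid, counted per litre of solution: crystals
- the numbers in the tables scatter by 1.5 percentage points (one standard deviation)
- steps that have been proposed: target -> over-reaction product; crystals <-> target; catalyst intermediate -> free catalyst + target; substrate + free catalyst -> catalyst intermediate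
- the earlier runs do not show what temperature does; that part of a forecast is a guess
- percentages count the whole charge, also what has not yet gone in
- no earlier run changes the charge of free catalyst; that part of a forecast is a guess

- the flasks by amount of target, in percent of the substrate charged, highest first, at 80 min (blue / green / ochre / amber)
- the amount of target, in percent of the substrate charged of the flask you put first, at 80 min
- the amount of target, in percent of the substrate charged of the flask you put last, at 80 min

In the proposed cycle, one turnover of the catalyst gives one unit of target. The load of a flask is the substrate charged per catalyst charged, which is 448 in amber.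

| flask | load |
|---|---|
| south-west | 77.0 |
| blue | 115 |
| amber | 448 |

Any percentage of target multiplied by the load gives turnovers, so the south-west reading of 40% at 30.0 min stands for 30.8 turnovers, net of what had already over-reacted. That is fewer than amber's load, although the south-west flask was at 80 °C. My own reckoning, a guess because no earlier run shows a cold flask or this catalyst charge, gives blue and amber equal turnovers at equal times. Amber then ends under blue, by about the factor above.

The forecast gives green > amber > blue > ochre, with 68% (48% to 85%) for the first flask and 12% (4% to 20%) for the last. For the cold pair it expects “about 50% in amber and about 40% in blue”, and there it differs from my reckoning.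

The flasks give green > blue > ochre > amber, with 34.2% in green, 11.2% in blue and 4.44% in amber. At 80 min, catalyst intermediate, the resting state in amber, holds 84.6% of the catalyst there and 56.6% in blue. Multiplied by their loads, the two targets are 19.9 turnovers in amber and 12.9 in blue, not equal as reckoned. Per occupied catalyst, however, they come to 23.5 and 22.8.

    target → over-reaction product (k = 9.40 × 10⁻⁴ s⁻¹, Ea = 104 kJ mol⁻¹)
    crystals ⇌ target, rate k2*(cs2 - [target]) while solid is left; crystals form when [target] > cs2 (solubility = 0.370 M, k = 0.0770 s⁻¹)
    catalyst intermediate → free catalyst + target (k = 0.200 s⁻¹, Ea = 83.0 kJ mol⁻¹)
    substrate + free catalyst → catalyst intermediate (k = 0.250 M⁻¹ s⁻¹, Ea = 68.0 kJ mol⁻¹)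
    (constants at 80 °C)

A neighbour of amber charged with 1.2 M of substrate has a load of 179 and 67.7% of its catalyst as intermediate, so amber's figure per occupied catalyst gives 8.88% of target. The computed flask gives 8.67%.

The runs are simulated on assumed constants; scatter was added.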